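**Retrosynthetic overview**
1. Target ⇐ selective O‑acetylation ⇐ triol ⇐ double singlet‑oxygen ene reaction (C2=C3 and C14=C15) of a bicyclic dienol, mirroring the late oxygenations of the presumed biogenesis.
2. Bicyclic dienol ⇐ one cationic cascade of a monocyclic, bisabolyl‑type tertiary ester: 1,2‑shift of ring carbon C1 from C6 to C7 (six‑ → seven‑membered ring), concerted with C6–C10 closure (five‑membered ring) and water capture at C11.
3. Monocyclic precursor ⇐ Markovnikov hydration of a tetraene ⇐ allyl–allyl coupling of metalated (R)‑limonene with geranyl bromide.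
4. Ring order: the six‑membered ring comes with limonene (the product of nature's 1,6‑closure); in step 3 it is expanded to the seven‑membered ring while the five‑membered ring closes.

Assumption: the presumed biogenesis is geranylgeranyl diphosphate → 1,6‑closure to a bisabolyl‑type C7 cation → 1,2‑shift of C1 from C6 to C7 with C6–C10 closure and water capture at C11 → ene‑type oxygenation at C2=C3 and C14=C15 → acetylation; geranylgeranyl numbering (chain C1–C15, methyl‑bearing C3, C7, C11, C15) is used for positions throughout.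

**Step 1**
Reactants: 1 (R)‑(+)‑limonene; 2 geranyl bromide
Product: 4 (4R)‑4‑[(5E)‑6,10‑dimethylundeca‑1,5,9‑trien‑2‑yl]‑1‑methylcyclohex‑1‑ene, via 10‑lithiolimonene 3 (not isolated)
Conditions: n‑BuLi, TMEDA, hexane, rt, 24 h; then 2, THF, −78 °C → rt
Reagents that add atoms: none
Why: n‑BuLi·TMEDA deprotonates limonene regioselectively at the isopropenyl methyl (the stereocentre is not part of the allyl anion and stays R), and the 2‑substituted allyllithium, whose two termini are equivalent, displaces the primary allylic bromide (SN2, Wurtz‑type allyl–allyl coupling) with retention of the E alkene, the classical metalation–alkylation entry to β‑bisabolene‑type dienes.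

**Step 2**
Reactants: 4 (4R)‑4‑[(5E)‑6,10‑dimethylundeca‑1,5,9‑trien‑2‑yl]‑1‑methylcyclohex‑1‑ene
Product: 6 (5E)‑6,10‑dimethyl‑2‑[(1R)‑4‑methylcyclohex‑3‑en‑1‑yl]undeca‑5,9‑dien‑2‑ol (both C7 epimers), via tertiary hydroperoxide 5 (not isolated)
Conditions: Co(acac)2 (20 mol %), PhSiH3, O2 (1 atm), i‑PrOH, 0 °C → rt; then PPh3
Reagents that add atoms: dioxygen, O=O
Why: Mukaiyama hydration (cobalt‑hydride hydrogen‑atom transfer, O2 capture of the tertiary radical, PPh3 reduction of the peroxide) is Markovnikov and kinetically selects the unhindered 1,1‑disubstituted alkene over the three trisubstituted ones; the new carbinol centre C7 forms as a mixture, which does not matter because C7 is ionised in step 3.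

**Step 3**
Reactants: 6 (5E)‑6,10‑dimethyl‑2‑[(1R)‑4‑methylcyclohex‑3‑en‑1‑yl]undeca‑5,9‑dien‑2‑ol
Product: 8 (2S)‑2‑[(1S,3aR,8aS)‑3a,6‑dimethyl‑1,2,3,3a,4,7,8,8a‑octahydroazulen‑1‑yl]‑6‑methylhept‑5‑en‑2‑ol, via tertiary trifluoroacetate 7 (not isolated)
Conditions: (CF3CO)2O, pyridine, CH2Cl2, −20 °C; then (CF3)2CHOH/H2O (95:5), 2,6‑di‑tert‑butylpyridine, −20 → 0 °C
Reagents that add atoms: water, O
Why: Proposed new method: buffered SN1 solvolysis of the tertiary trifluoroacetate in the strongly ionising, weakly nucleophilic solvent generates only the C7 (bisabolyl‑type) cation, and in the folded conformer the C10=C11 π bond attacks C6 anti to C1 while C1 migrates suprafacially from C6 to C7, so that the uphill secondary cycloheptyl cation is never a free intermediate (concerted Wagner–Meerwein 1,2‑alkyl shift/5‑exo cation–olefin closure); inversion at C6 turns the R centre of limonene into 6S, the rotamer with C8 eclipsing H6 gives the trans ring junction (7R), the alkene reacts on the face that puts C11 syn to C5 (10S), and water adds to the C11 cation anti across the E alkene (11S); the closest known reaction types are tail‑to‑head terpene cyclisations through bisabolyl cations and water‑terminated cation–olefin cyclisations in fluorinated alcohols, where a 1,2‑hydride shift to acorane‑type spirocycles is the usual competitor.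

**Step 4**
Reactants: 8 (2S)‑2‑[(1S,3aR,8aS)‑3a,6‑dimethyl‑1,2,3,3a,4,7,8,8a‑octahydroazulen‑1‑yl]‑6‑methylhept‑5‑en‑2‑ol
Product: 10 (1S,3aR,5S,8aS)‑1‑[(2S,4E)‑2,6‑dihydroxy‑6‑methylhept‑4‑en‑2‑yl]‑3a‑methyl‑6‑methylidenedecahydroazulen‑5‑ol, via bis‑hydroperoxide 9 (not isolated)
Conditions: O2, hν (visible), tetraphenylporphyrin (metal‑free, cat.), CH2Cl2, 0 °C; then PPh3
Reagents that add atoms: dioxygen, O=O
Why: Double Schenck ene reaction: singlet oxygen adds suprafacially to each trisubstituted alkene with allylic transposition, at the ring from the α face opposite the angular methyl with abstraction of a C3‑methyl hydrogen (2S hydroperoxide, exocyclic methylene) and in the side chain with abstraction from C13 (tertiary hydroperoxide, E alkene), and PPh3 reduces both O–O bonds without touching alkenes or stereocentres; the regioisomeric ene products are removed by chromatography.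

**Step 5**
Reactants: 10 (1S,3aR,5S,8aS)‑1‑[(2S,4E)‑2,6‑dihydroxy‑6‑methylhept‑4‑en‑2‑yl]‑3a‑methyl‑6‑methylidenedecahydroazulen‑5‑ol; 11 acetic anhydride
Product: 12 (1S,3aR,5S,8aS)‑1‑[(2S,4E)‑2,6‑dihydroxy‑6‑methylhept‑4‑en‑2‑yl]‑3a‑methyl‑6‑methylidenedecahydroazulen‑5‑yl acetate
Conditions: pyridine, DMAP (cat.), CH2Cl2, 0 °C
Reagents that add atoms: acetic anhydride, CC(=O)OC(C)=O
Why: DMAP‑catalysed acylation esterifies only the secondary allylic alcohol because both tertiary alcohols are too hindered to react at 0 °C, and no stereocentre is touched.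

**Compound list**
1 | (R)‑(+)‑limonene, (4R)‑1‑methyl‑4‑(prop‑1‑en‑2‑yl)cyclohex‑1‑ene | CC1=CC[C@@H](CC1)C(C)=C | starting material
2 | geranyl bromide, (2E)‑1‑bromo‑3,7‑dimethylocta‑2,6‑diene | CC(C)=CCC/C(C)=C/CBr | starting material
3 | 10‑lithiolimonene, {2‑[(1R)‑4‑methylcyclohex‑3‑en‑1‑yl]prop‑2‑en‑1‑yl}lithium (TMEDA complex) | CC1=CC[C@@H](CC1)C(=C)C[Li] | intermediate
4 | (4R)‑4‑[(5E)‑6,10‑dimethylundeca‑1,5,9‑trien‑2‑yl]‑1‑methylcyclohex‑1‑ene | CC1=CC[C@@H](CC1)C(=C)CC/C=C(\C)CCC=C(C)C | intermediate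
5 | (5E)‑2‑hydroperoxy‑6,10‑dimethyl‑2‑[(1R)‑4‑methylcyclohex‑3‑en‑1‑yl]undeca‑5,9‑diene, both C7 epimers | CC1=CC[C@@H](CC1)C(C)(OO)CC/C=C(\C)CCC=C(C)C | intermediate
6 | (5E)‑6,10‑dimethyl‑2‑[(1R)‑4‑methylcyclohex‑3‑en‑1‑yl]undeca‑5,9‑dien‑2‑ol, both C7 epimers | CC1=CC[C@@H](CC1)C(C)(O)CC/C=C(\C)CCC=C(C)C | intermediate
7 | trifluoroacetate of 6, (5E)‑6,10‑dimethyl‑2‑[(1R)‑4‑methylcyclohex‑3‑en‑1‑yl]undeca‑5,9‑dien‑2‑yl trifluoroacetate | CC1=CC[C@@H](CC1)C(C)(OC(=O)C(F)(F)F)CC/C=C(\C)CCC=C(C)C | intermediate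
8 | (2S)‑2‑[(1S,3aR,8aS)‑3a,6‑dimethyl‑1,2,3,3a,4,7,8,8a‑octahydroazulen‑1‑yl]‑6‑methylhept‑5‑en‑2‑ol (trans‑fused; 6S,7R,10S,11S in chain numbering) | C1=C(C)CC[C@H]2[C@@H]([C@@](C)(O)CCC=C(C)C)CC[C@]2(C)C1 | intermediate
9 | (2S,4E)‑6‑hydroperoxy‑2‑[(1S,3aR,5S,8aS)‑5‑hydroperoxy‑3a‑methyl‑6‑methylidenedecahydroazulen‑1‑yl]‑6‑methylhept‑4‑en‑2‑ol | C=C1CC[C@H]2[C@@H]([C@@](C)(O)C/C=C/C(C)(C)OO)CC[C@]2(C)C[C@@H]1OO | intermediate
10 | (1S,3aR,5S,8aS)‑1‑[(2S,4E)‑2,6‑dihydroxy‑6‑methylhept‑4‑en‑2‑yl]‑3a‑methyl‑6‑methylidenedecahydroazulen‑5‑ol | C=C1CC[C@H]2[C@@H]([C@@](C)(O)C/C=C/C(C)(C)O)CC[C@]2(C)C[C@@H]1O | intermediate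
11 | acetic anhydride | CC(=O)OC(C)=O | starting material
12 | (1S,3aR,5S,8aS)‑1‑[(2S,4E)‑2,6‑dihydroxy‑6‑methylhept‑4‑en‑2‑yl]‑3a‑methyl‑6‑methylidenedecahydroazulen‑5‑yl acetate (CNP0290154.1) | C=C1CC[C@H]2[C@@H]([C@@](C)(O)C/C=C/C(C)(C)O)CC[C@]2(C)C[C@@H]1OC(C)=O | target

**Totals**
Total step count: 5. Longest linear sequence: 5 steps (from 1).

**Steps most likely to fail**

Step 3 (by far the riskiest). The free C7 cation can undergo a 1,2‑hydride shift from C6 followed by spirocyclisation to acorane‑type products, which is what such cations normally do in a flask. It can also lose a proton to give trienes, and the alkene can attack C6 with its other face, giving the 10,11‑bis‑epimer. The target's side chain sits on the more hindered face, so this face selectivity is the least secure stereochemical element. Fallback: set out from tetraene 4 and come back at 8, replacing C–O heterolysis by metal‑hydride hydrogen‑atom transfer with radical–polar crossover. The reagents are Co(salen) (N,N′‑bis(salicylidene)ethylenediaminatocobalt, divalent cobalt), N‑fluoro‑2,4,6‑trimethylpyridinium tetrafluoroborate and PhSiH3 in (CF3)2CHOH/CH2Cl2/H2O. Hydrogen‑atom transfer occurs only at the 1,1‑disubstituted alkene and gives the C7 radical, which is captured and oxidised to a tertiary alkyl on tetravalent cobalt. This metal‑bound electrophile would be displaced in an SN2‑like manner by the migrating C1–C6 bond while C10=C11 closes on C6 and water caps C11, so no free, long‑lived C7 cation is available for the hydride shift. This is equally unproven and does not address the face selectivity at C10. It needs neither step 2 nor an acid and makes no new isolable compound (F0).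

Step 4. Two trisubstituted alkenes each have competing ene modes: ring‑hydrogen abstraction at C1 or C4 instead of the C3 methyl, and methyl abstraction instead of C13 in the side chain (about 1:1). The yield of the doubly correct isomer will be low. Fallback: set out from 8 and come back at 10 by stepwise, regiocontrolled oxygen transposition. m‑CPBA (2.2 equiv, NaHCO3, CH2Cl2) epoxidises both trisubstituted alkenes, the ring one from the α face, to the bis‑epoxide F1. Sodium benzeneselenolate (from (PhSe)2/NaBH4, EtOH) opens the unhindered side‑chain epoxide at its secondary carbon C14 to the β‑hydroxy selenide F2. H2O2 oxidises this to the selenoxide F3, whose syn elimination can only run towards C13 and gives the (E)‑allylic tertiary alcohol, epoxy diol F4. Diethylaluminium 2,2,6,6‑tetramethylpiperidide then isomerises the ring epoxide by removing a proton from the C3 methyl, and aqueous work‑up gives triol 10 with the C2 oxygen on the α face.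

Step 1. Metalation of limonene may be incomplete, and the allyllithium can attack geranyl bromide in the SN2′ sense (linalyl‑type isomer) or give Wurtz homocoupling. Fallback: set out from 1 (with 2) and come back at 6, building the C7–C8 bond by enolate alkylation instead. OsO4 (cat.)/NaIO4 in aqueous dioxane cleaves only the 1,1‑disubstituted alkene of limonene, via the diol F5, to (R)‑4‑acetyl‑1‑methylcyclohexene F6. Lithium diisopropylamide (THF, −78 °C) gives the kinetic, methyl‑side lithium enolate F7 without touching the ring stereocentre. Alkylation with 2 gives the ketone F8, and MeMgBr (THF, 0 °C) followed by aqueous work‑up gives 6 as both C7 epimers. This also bypasses the chemoselective hydration of step 2.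

**Further compounds**
F0 | step 3 | none | none
F1 | step 4 | bis‑epoxide of 8: (2S,3R)‑2,3‑epoxide on the α face of the ring and 14,15‑epoxide (C14 epimers) | C[C@@]13CC[C@H]2[C@@H]([C@@](C)(O)CCC4OC4(C)C)CC[C@]2(C)C[C@@H]1O3
F2 | step 4 | β‑hydroxy selenide: ring (2S,3R)‑epoxide retained, C14 phenylselanyl, C15 hydroxyl | C[C@@]13CC[C@H]2[C@@H]([C@@](C)(O)CCC([Se]c4ccccc4)C(C)(C)O)CC[C@]2(C)C[C@@H]1O3
F3 | step 4 | selenoxide of F2 | C[C@@]13CC[C@H]2[C@@H]([C@@](C)(O)CCC([Se](=O)c4ccccc4)C(C)(C)O)CC[C@]2(C)C[C@@H]1O3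
F4 | step 4 | epoxy diol: ring (2S,3R)‑epoxide, side chain (2S,4E)‑2,6‑dihydroxy‑6‑methylhept‑4‑en‑2‑yl | C[C@@]13CC[C@H]2[C@@H]([C@@](C)(O)C/C=C/C(C)(C)O)CC[C@]2(C)C[C@@H]1O3
F5 | step 1 | (4R)‑p‑menth‑1‑ene‑8,9‑diol (C8 epimers) | CC1=CC[C@@H](CC1)C(C)(O)CO
F6 | step 1 | (R)‑4‑acetyl‑1‑methylcyclohexene, 1‑[(1R)‑4‑methylcyclohex‑3‑en‑1‑yl]ethan‑1‑one | CC1=CC[C@@H](CC1)C(C)=O
F7 | step 1 | lithium 1‑[(1R)‑4‑methylcyclohex‑3‑en‑1‑yl]ethen‑1‑olate | CC1=CC[C@@H](CC1)C(=C)O[Li]
F8 | step 1 | (4E)‑5,9‑dimethyl‑1‑[(1R)‑4‑methylcyclohex‑3‑en‑1‑yl]deca‑4,8‑dien‑1‑one | CC1=CC[C@@H](CC1)C(=O)CC/C=C(\C)CCC=C(C)C
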